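The 1,2-dioxolane (O1–O2–C3–C4–C5) is taken apart across C4–C3 and O1–C5 into a silylperoxy ketal of methyl acetoacetate and a chiral 2-methyl-1-alkene. The key step exploits two latent functions of the ring: C3, which carries O2, a methyl and the acetate arm, is a masked ketone carbon, and C4–C5 is a masked 1,1-disubstituted alkene. An SnCl4-mediated peroxycarbenium annulation joins the alkene CH2 (C4) to C3 and lets the peroxide oxygen close on the tertiary C5 cation, so one operation builds the ring and both quaternary centres. C2' stems from catalytic asymmetric conjugate addition; the ring centres are not substrate-controlled and the diastereomers are separated.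

Key step: step 5

Assumption: the (S,RP) enantiomer of the ferrocenyl diphosphine is taken to deliver the (R)-ketone 4 from this enone and Grignard pairing; if the sense of induction is the opposite, the mirror-image ligand is used with no other change.

Step 1
Reactants: 1 6-bromohex-1-ene; 2 (E)-pent-3-en-2-one
Product: 4 (R)-4-methyldec-9-en-2-one, via hex-5-en-1-ylmagnesium bromide 3 (not isolated)
Conditions: Mg, Et2O, 0 °C; then 2, CuBr·SMe2 (5 mol %), (S)-1-[(RP)-2-(diphenylphosphino)ferrocenyl]ethyldicyclohexylphosphine (6 mol %), t-BuOMe, −75 °C; aq. NH4Cl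
Reagents that add atoms: none
Why: Copper-catalysed asymmetric conjugate addition of a Grignard reagent to a linear (E)-enone should set the methyl-bearing stereocenter (the later C2', R) by ligand control of the enone face, the terminal vinyl group being inert.

Step 2
Reactants: 4 (R)-4-methyldec-9-en-2-one
Product: 5 (R)-2,4-dimethyldeca-1,9-diene
Conditions: Ph3PCH3Br, KOt-Bu, THF, 0 °C to rt
Reagents that add atoms: methyltriphenylphosphonium bromide, C[P+](c1ccccc1)(c1ccccc1)c1ccccc1.[Br-]
Why: Wittig methylenation of the methyl ketone should give the 1,1-disubstituted alkene, and the stereocenter is β to the carbonyl and cannot epimerise.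

Step 3
Reactants: 6 methyl 3-methylbut-3-enoate
Product: 7 methyl 3-hydroperoxy-3-methoxybutanoate (racemic)
Conditions: O3, CH2Cl2/MeOH, −78 °C; N2 purge
Reagents that add atoms: ozone, [O-][O+]=O; methanol, CO
Why: Ozonolysis in methanol (Criegee cleavage) should place the carbonyl oxide on the disubstituted carbon, where methanol traps it as the α-methoxy hydroperoxide with loss of formaldehyde.

Step 4
Reactants: 7 methyl 3-hydroperoxy-3-methoxybutanoate
Product: 8 methyl 3-methoxy-3-[(triethylsilyl)peroxy]butanoate (racemic)
Conditions: Et3SiCl, imidazole, DMF, 0 °C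
Reagents that add atoms: chlorotriethylsilane, CC[Si](Cl)(CC)CC
Why: O-Silylation of the hydroperoxide under mild base should give the silylperoxy ketal that serves as the peroxycarbenium precursor.

Step 5
Reactants: 5 (R)-2,4-dimethyldeca-1,9-diene; 8 methyl 3-methoxy-3-[(triethylsilyl)peroxy]butanoate
Product: 11 methyl 2-[(3S,5R)-3,5-dimethyl-5-[(2R)-2-methyloct-7-en-1-yl]-1,2-dioxolan-3-yl]acetate, via silylperoxycarbenium ion 9 (not isolated), via tertiary carbocation 10 (not isolated)
Conditions: SnCl4 (1.1 equiv), CH2Cl2, −78 °C (8 in 1.5-fold excess); aq. NaHCO3; preparative HPLC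
Reagents that add atoms: none
Why: SnCl4 abstracts the methoxy group of 8 to give silylperoxycarbenium ion 9, whose carbon (C3) is attacked by the CH2 terminus of the 2-methyl-1-alkene of 5 in Markovnikov fashion (new C4–C3 bond) to give tertiary cation 10, and the silyl-bearing peroxide oxygen then captures C5 (new O1–C5 bond) with loss of the triethylsilyl group, so the dioxolane is closed in the same operation. The closest known reaction type is the Lewis-acid-mediated [3+2] annulation of silylperoxy ketals with alkenes, a Prins-type addition followed by cation capture. The ring forms by intermolecular C–C union followed by five-membered capture of the tertiary cation by the tethered peroxide oxygen; C5 carries no π bond or leaving group at that stage, so there is no exo/endo constraint. C3 is created in the C–C event on an acyclic, unbiased cation, and C5 in the capture, where the tin-bound ester arm is expected to send the branched chain to the opposite face (3,5-trans, as the target requires); neither centre is controlled relative to the remote C2' methyl, so 11 has to be separated from its (3R,5S)-trans partner and the cis pair by preparative HPLC. The step needs chemoselectivity for the 1,1-disubstituted over the terminal vinyl alkene, secured by the large nucleophilicity gap (tertiary versus secondary cation), and needs capture to outrun proton loss from 9 or 10, which the five-membered geometry and −78 °C should favour.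

Step 6
Reactants: 11 methyl 2-[(3S,5R)-3,5-dimethyl-5-[(2R)-2-methyloct-7-en-1-yl]-1,2-dioxolan-3-yl]acetate
Product: 12 methyl 2-[(3S,5R)-3,5-dimethyl-5-[(2R)-2-methyl-7-oxoheptyl]-1,2-dioxolan-3-yl]acetate
Conditions: O3, CH2Cl2, −78 °C; then Me2S, −78 °C to rt
Reagents that add atoms: ozone, [O-][O+]=O
Why: Ozonolysis with reductive work-up should cleave the only remaining alkene, the terminal vinyl group, to the aldehyde, the dialkyl peroxide and the ester being inert to ozone and dimethyl sulfide.

Step 7
Reactants: 13 styrene; 14 pent-4-en-1-ol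
Product: 15 (E)-5-phenylpent-4-en-1-ol
Conditions: second-generation Grubbs catalyst (3 mol %), styrene (3 equiv), CH2Cl2, 40 °C
Reagents that add atoms: none
Why: Olefin cross-metathesis of styrene with a terminal alkene is thermodynamically E-selective and tolerates the free alcohol.

Step 8
Reactants: 15 (E)-5-phenylpent-4-en-1-ol; 16 1-phenyl-1H-tetrazole-5-thiol
Product: 17 1-phenyl-5-{[(4E)-5-phenylpent-4-en-1-yl]sulfanyl}-1H-tetrazole
Conditions: PPh3, DIAD, THF, 0 °C to rt
Reagents that add atoms: none
Why: Mitsunobu thioetherification should convert the primary alcohol into the tetrazolyl sulfide with the acidic heteroaryl thiol as nucleophile.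

Step 9
Reactants: 17 1-phenyl-5-{[(4E)-5-phenylpent-4-en-1-yl]sulfanyl}-1H-tetrazole
Product: 18 1-phenyl-5-{[(4E)-5-phenylpent-4-en-1-yl]sulfonyl}-1H-tetrazole
Conditions: 30% aq. H2O2, (NH4)6Mo7O24·4H2O (10 mol %), EtOH, 0 °C to rt
Reagents that add atoms: hydrogen peroxide, OO
Why: Molybdate-catalysed sulfide oxidation with hydrogen peroxide should reach the sulfone without epoxidising the styrenyl alkene.

Step 10
Reactants: 12 methyl 2-[(3S,5R)-3,5-dimethyl-5-[(2R)-2-methyl-7-oxoheptyl]-1,2-dioxolan-3-yl]acetate; 18 1-phenyl-5-{[(4E)-5-phenylpent-4-en-1-yl]sulfonyl}-1H-tetrazole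
Product: 20 methyl 2-[(3S,5R)-3,5-dimethyl-5-[(2R,7E,11E)-2-methyl-12-phenyldodeca-7,11-dien-1-yl]-1,2-dioxolan-3-yl]acetate, via potassium sulfonyl carbanion 19 (not isolated)
Conditions: 18, KN(SiMe3)2, DME, −60 °C, 30 min; then 12, −60 °C to rt
Reagents that add atoms: none
Why: Julia–Kocienski olefination of an unbranched aldehyde with a pre-metalated 1-phenyltetrazolyl sulfone in DME should give the (E)-alkene by addition, Smiles rearrangement and loss of SO2 and tetrazolate, and the soft sulfonyl carbanion should not deprotonate the β-peroxy ester.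

Step 11
Reactants: 20 methyl 2-[(3S,5R)-3,5-dimethyl-5-[(2R,7E,11E)-2-methyl-12-phenyldodeca-7,11-dien-1-yl]-1,2-dioxolan-3-yl]acetate
Product: 21 2-[(3S,5R)-3,5-dimethyl-5-[(2R,7E,11E)-2-methyl-12-phenyldodeca-7,11-dien-1-yl]-1,2-dioxolan-3-yl]acetic acid
Conditions: LiOH, THF/H2O, 0 °C; then 1 M HCl to pH 3
Reagents that add atoms: lithium hydroxide, [Li+].[OH-]
Why: Saponification of the methyl ester at 0 °C should release the acid, since dialkyl peroxides are stable to cold aqueous hydroxide and no stereocenter is touched.

Compound list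
1 | 6-bromohex-1-ene | C=CCCCCBr | starting material
2 | (E)-pent-3-en-2-one | C/C=C/C(C)=O | starting material
3 | hex-5-en-1-ylmagnesium bromide | C=CCCCC[Mg]Br | intermediate
4 | (R)-4-methyldec-9-en-2-one | C[C@H](CCCCC=C)CC(C)=O | intermediate
5 | (R)-2,4-dimethyldeca-1,9-diene | C[C@H](CCCCC=C)CC(C)=C | intermediate
6 | methyl 3-methylbut-3-enoate | C=C(C)CC(=O)OC | starting material
7 | methyl 3-hydroperoxy-3-methoxybutanoate (racemic) | COC(C)(OO)CC(=O)OC | intermediate
8 | methyl 3-methoxy-3-[(triethylsilyl)peroxy]butanoate (racemic) | CC[Si](CC)(CC)OOC(C)(OC)CC(=O)OC | intermediate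
9 | silylperoxycarbenium ion, (4-methoxy-4-oxobutan-2-ylidene)[(triethylsilyl)oxy]oxonium | CC[Si](CC)(CC)O[O+]=C(C)CC(=O)OC | intermediate
10 | tertiary carbocation at C5 carrying the (3S)-silylperoxy acetate unit and the (R)-2-methyloct-7-enyl chain | C[C@H](CCCCC=C)C[C+](C)C[C@@](C)(CC(=O)OC)OO[Si](CC)(CC)CC | intermediate
11 | methyl 2-[(3S,5R)-3,5-dimethyl-5-[(2R)-2-methyloct-7-en-1-yl]-1,2-dioxolan-3-yl]acetate | C[C@H](CCCCC=C)C[C@]1(C)C[C@@](C)(CC(=O)OC)OO1 | intermediate
12 | methyl 2-[(3S,5R)-3,5-dimethyl-5-[(2R)-2-methyl-7-oxoheptyl]-1,2-dioxolan-3-yl]acetate | C[C@H](CCCCC=O)C[C@]1(C)C[C@@](C)(CC(=O)OC)OO1 | intermediate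
13 | styrene | C=Cc1ccccc1 | starting material
14 | pent-4-en-1-ol | C=CCCCO | starting material
15 | (E)-5-phenylpent-4-en-1-ol | OCCC/C=C/c1ccccc1 | intermediate
16 | 1-phenyl-1H-tetrazole-5-thiol | Sc1nnnn1-c1ccccc1 | starting material
17 | 1-phenyl-5-{[(4E)-5-phenylpent-4-en-1-yl]sulfanyl}-1H-tetrazole | c1ccccc1/C=C/CCCSc1nnnn1-c1ccccc1 | intermediate
18 | 1-phenyl-5-{[(4E)-5-phenylpent-4-en-1-yl]sulfonyl}-1H-tetrazole | c1ccccc1/C=C/CCCS(=O)(=O)c1nnnn1-c1ccccc1 | intermediate
19 | potassium (4E)-5-phenyl-1-[(1-phenyl-1H-tetrazol-5-yl)sulfonyl]pent-4-en-1-ide | [K+].c1ccccc1/C=C/CC[CH-]S(=O)(=O)c1nnnn1-c1ccccc1 | intermediate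
20 | methyl 2-[(3S,5R)-3,5-dimethyl-5-[(2R,7E,11E)-2-methyl-12-phenyldodeca-7,11-dien-1-yl]-1,2-dioxolan-3-yl]acetate | C[C@H](CCCC/C=C/CC/C=C/c1ccccc1)C[C@]1(C)C[C@@](C)(CC(=O)OC)OO1 | intermediate
21 | 2-[(3S,5R)-3,5-dimethyl-5-[(2R,7E,11E)-2-methyl-12-phenyldodeca-7,11-dien-1-yl]-1,2-dioxolan-3-yl]acetic acid | C[C@H](CCCC/C=C/CC/C=C/c1ccccc1)C[C@]1(C)C[C@@](C)(CC(=O)O)OO1 | target

Total step count: 11. Longest linear sequence: 6 steps (steps 1, 2, 5, 6, 10, 11).

Steps most likely to fail

Step 5. The annulation has no facial control relative to C2', and the trans preference rests only on the tin-bound ester arm. Proton loss from the ester-flanked peroxycarbenium ion, or capture of the C5 cation by the ester carbonyl, may also compete with peroxide closure. The fallback sets out from 4 and comes back at 11; it closes the ring through oxygen and sets C3 under ring control. The lithium enolate of acetone (LiN(i-Pr)2, THF, −78 °C) is added to 4 to give the tertiary aldol (6R)-4-hydroxy-4,6-dimethyldodec-11-en-2-one F1. Treatment with 50% H2O2 and catalytic H2SO4 exchanges the tertiary hydroxyl for a hydroperoxide, which closes on the ketone to the cyclic peroxyhemiketal 3,5-dimethyl-5-[(2R)-2-methyloct-7-en-1-yl]-1,2-dioxolan-3-ol F2. MeOH with catalytic TsOH gives 3-methoxy-3,5-dimethyl-5-[(2R)-2-methyloct-7-en-1-yl]-1,2-dioxolane F3. TiCl4 and 1-methoxy-1-(trimethylsilyloxy)ethene in CH2Cl2 at −78 °C should then add the acetate arm to the cyclic peroxycarbenium ion anti to the larger C5 substituent, giving 11. C5 is still formed without control in this sequence, and its epimer has to be removed by chromatography.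

Step 3. The primary ozonide may fragment in the opposite sense, putting the carbonyl oxide on the CH2 carbon and leaving methyl acetoacetate instead of 7. The fallback sets out from 6 and comes back at 7. Reductive ozonolysis (O3, CH2Cl2, −78 °C; then Me2S) is used on purpose to give methyl 3-oxobutanoate F4. Trimethyl orthoformate, MeOH and catalytic TsOH convert it into methyl 3,3-dimethoxybutanoate F5. Acid-catalysed exchange of one methoxy group with ethereal H2O2 (catalytic BF3·OEt2, 0 °C) should then give 7.

Step 10. The metalated sulfone may deprotonate the ester α-position and open the dioxolane by β-elimination at C3, and E selectivity may erode. The fallback sets out from 12 and comes back at 21 by reversing the order of the last two operations. 12 is saponified first (LiOH, THF/H2O, 0 °C) to 2-[(3S,5R)-3,5-dimethyl-5-[(2R)-2-methyl-7-oxoheptyl]-1,2-dioxolan-3-yl]acetic acid F6. Its potassium carboxylate (1 equiv KN(SiMe3)2), which is far less prone to α-deprotonation, is then added to 19 in DME at −60 °C to give 21 directly.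

Further compounds
F1 | step 5 | (6R)-4-hydroxy-4,6-dimethyldodec-11-en-2-one (both C4 epimers) | C[C@H](CCCCC=C)CC(C)(O)CC(C)=O
F2 | step 5 | 3,5-dimethyl-5-[(2R)-2-methyloct-7-en-1-yl]-1,2-dioxolan-3-ol | C[C@H](CCCCC=C)CC1(C)CC(C)(O)OO1
F3 | step 5 | 3-methoxy-3,5-dimethyl-5-[(2R)-2-methyloct-7-en-1-yl]-1,2-dioxolane | C[C@H](CCCCC=C)CC1(C)CC(C)(OC)OO1
F4 | step 3 | methyl 3-oxobutanoate | CC(=O)CC(=O)OC
F5 | step 3 | methyl 3,3-dimethoxybutanoate | COC(C)(OC)CC(=O)OC
F6 | step 10 | 2-[(3S,5R)-3,5-dimethyl-5-[(2R)-2-methyl-7-oxoheptyl]-1,2-dioxolan-3-yl]acetic acid | C[C@H](CCCCC=O)C[C@]1(C)C[C@@](C)(CC(=O)O)OO1
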